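- If a product percent at a given clock time does not change with the charge, you can read every flask off one curve, and you need only a small correction for what has not yet reacted.

| setting | birch | larch | Monday's | Thursday's |
|---|---|---|---|---|
| left-handed substrate | 15 mM | 24 mM | 11 mM | 11 mM |
| right-handed substrate | 15 mM | 24 mM | 11 mM | 11 mM |
| gas | 6.3 mM (held) | 6.3 mM (held) | 6.3 mM (held) | 6.3 mM (held) |
| remark | run made earlier | run made earlier |  |  |
| time |  |  | 2.5 min | 5.0 min |

| run | time / min | left-handed product / % | right-handed product / % |
|---|---|---|---|
| birch | 0.667 | 40 | 22 |
| birch | 1.33 | 53 | 32 |
| birch | 2.00 | 58 | 36 |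
| birch | 2.50 | 59 | 39 |
| birch | 3.00 | 58 | 37 |
| larch | 0.667 | 39 | 21 |
| larch | 1.33 | 53 | 31 |
| larch | 2.00 | 58 | 36 |
| larch | 2.50 | 58 | 36 |
| larch | 3.00 | 59 | 35 |

(readings scatter by 1.5 percentage points)

- partner is single-handed; left-handed substrate and right-handed substrate are mirror images of each other, charged as a racemate, each of them at the stated concentration
- at the start none of the gas is in solution
- an excess is the difference of the two amounts in percent of their sum
- an excess is below zero if the other one leads
- the handed part of partner does not stay in what it makes, so the products of the two hands are mirror images too

- which of the two ends with the higher excess of left-handed product over right-handed product in the product ("neither" if they lie within 2 percentage points) (Monday's / Thursday's / neither)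
- excess of left-handed product over right-handed product in the product at the end, Monday's
- excess of left-handed product over right-handed product in the product at the end, Thursday's

- Birch at 15 mM and larch at 24 mM agree within the scatter at each reading, so I treat consumption as pseudo-first-order and apply their curve at 11 mM.
- First rung: at 0.667 min, the two runs leave a pooled remainder r of 39.0%. That gives a rate constant k of 1.41 min⁻¹, and the pooled excess E there is 29.5%.
- Second rung: the readings from 2.00 min to 3.00 min pool to a plateau excess of 23.0%.
- The tail weight s is the excess points above this plateau per point of charge unreacted, here 0.166. So E = plateau + s·r.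
- Last rung: Monday's stops at 3.53 times 1/k, with r = 2.93%, and Thursday's at 7.06 times 1/k, with r = 0.0860%. My reckoning gives 23.5% and 23.0%, a gap of 0.50 percentage points, less than the margin.
- The forecast says neither, with 23.5% and 23%: “About 97% is converted by 2.5 minutes, so the extra time to 5 minutes adds only a little late, less selective product.”
- The flask gives neither, with 23.2% for Monday's and 22.9% for Thursday's. At Monday's end the two substrates and the achiral form together hold 1.97% of the charge, and s turns that into 0.33 points; the computed gap between the flasks is 0.30 points.

    partner + left-handed substrate → left-handed product (k = 13.0 M⁻¹ s⁻¹)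
    partner + right-handed substrate → right-handed product (k = 5.70 M⁻¹ s⁻¹)
    left-handed substrate ⇌ achiral form (K = 0.310, k = 0.0400 s⁻¹)
    right-handed substrate ⇌ achiral form (K = 0.310, k = 0.0400 s⁻¹)
    gas ⇌ partner, rate k5*(csat - [partner]) (kL = 0.400 s⁻¹)
    partner → decomposition product (k = 1.10 × 10⁻⁴ s⁻¹)
    partner → decomposed reagent (k = 0.250 s⁻¹)

- Read Monday's at 40 s instead: the two substrates and the achiral form hold 37.5%, so the plateau plus s·r gives 29.2%. The computed excess is 28.0%.

(The data stem from a simulated flask with constants of no real substance, noise included.)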